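## Structural features

- **Skeleton.** The target is a 1,7-diarylheptanoid. Chain carbons C1 to C5 and one oxygen form a tetrahydropyran, with pyran numbering O1, C2 = chain C1, C4 = chain C3 and C6 = chain C5. Ring A (3',4'-dihydroxy-5'-methoxyphenyl) sits directly on C2. Ring B (4''-hydroxy-3''-methoxyphenyl) is joined to C6 through the ethylene C6–C7 of the chain.
- **Stereocentres.** C2, C4 and C6 are all S. No two are adjacent, because a CH2 group separates each pair. Ring A and the side chain are cis (diequatorial), and the acetate is trans to both, hence axial.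
- **Fragile groups.** These are the air- and base-sensitive catechol of ring A, the secondary acetate that must survive beside three free phenols, and the benzylic ether bond O1–C2, which ionises easily because ring A is a strong donor.
- **Real difficulty.** The triad must be set in the absolute sense with an axial oxygen, next to an arene that makes cationic closures reversible. The two halves of the chain must also be told apart, although they differ only by O3'–H.
- **Feature exploited by the key step.** O4'–H of ring A is para to C1', the carbon bound to C2, and both ortho positions C3' and C5' carry oxygen. The bond O1–C2 is therefore the 1,6-adduct of an alcohol to the p-quinone methide of ring A, and C2 may be a plain benzylic CH2 in the precursor.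
- **Consequence.** Without O1–C2 the molecule is a nearly C2-symmetric acyclic 3,5-diol, which maps onto a flat, achiral β-diketone.

## Logic of the disconnections

**13 to 12.** The O–H bonds at O3' and O4'' are exchanged for O–Si bonds. The catechol then appears only in the last step, and the phenols can be freed by fluoride, which does not attack the acetate. The forward step must be buffered and non-basic.

**12 to 11.** The C4–O(acetate) bond is cut with inversion. The axial oxygen is the one element a chair-controlled closure does not deliver. Cutting with inversion turns the triad into the all-equatorial arrangement, which is both the kinetic and the thermodynamic product of ring closure. The forward step must be an SN2 reaction at a secondary ring carbon with acetate as nucleophile, beside a hindered free phenol.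

**11 to 9, through 10 (key).**
- The O1–C2 bond is cut and replaced by a C–H bond.
- In one sentence: acyclic 9, whose chain C1 is an unfunctionalised benzylic CH2, is closed to the pyran by oxidation of ring A to a p-quinone methide and 1,6-addition of the C5 hydroxyl.
- The ring disappears, one stereocentre disappears, C1 loses all functionality, and the two carbinols no longer need separate handling.
- The forward step must oxidise at C1 and not at C7, which is met by leaving O4'–H as the only free phenol. It must also stop after one two-electron oxidation.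

**9 to 8.** The two carbinol C–H bonds at chain C3 and C5 are cut. An anti-1,3-diol is the characteristic product of BINAP–ruthenium hydrogenation of a β-diketone, so both remaining stereocentres fall back on one catalyst and 8 is achiral. Catalyst control is needed in both reductions.

**8 to 7 to 6.** The four C–H bonds at C1, C2, C6 and C7 are removed, restoring two C=C bonds. O4' regains a benzyl group, and the two O–Si bonds are then cut. One hydrogenation saturates the chain and unmasks exactly the phenol that the key step needs. Benzyl must sit on O4' only, and silyl on O3' and O4''.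

**6 to 5 + 2.** The C1=C2 bond is cut, which detaches ring A as an aldehyde. The forward condensation must occur at the terminal CH3 of 5 and not at its central CH2.

**5 to 3 + 4.** The C6=C7 bond is cut. Five of the seven chain carbons come from 4, and ring B with C7 comes from 3. The forward step must stop at mono-condensation.

**2 to 1.** The O4'–CH2Ph bond is cut. The forward step must distinguish O4'–H from O3'–H, which their different acidity allows.

## Other disconnections considered

**Alternative 1:** Prins cyclisation (the first that comes to mind).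
- Cut: O1–C2, C2–C3 and C4–O.
- Forward key step: homoallylic alcohol A1 and aldehyde A2 condense under acid to an oxocarbenium ion, which closes to the all-cis alcohol A3. A3 would need the same inversion at C4.
- Ground: the three donor oxygens of ring A stabilise the oxocarbenium ion, so ring closure should slow relative to 2-oxonia-Cope rearrangement. That rearrangement opens a path to loss of configuration at C6 and to exchange of side chains.
- A1 also needs its own asymmetric allylation after a multistep chain extension. The chosen plan never places a cation next to a stereocentre that is already set, and it needs one chiral catalyst only.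

**Alternative 2:** oxa-Michael closure.
- Cut: O1–C2 at the ketone oxidation level.
- Forward key step: 6-endo-trig oxa-Michael addition of hydroxy enone A4 to pyranone A5, followed by a bulky hydride and acetylation.
- Ground: the β-carbon of A4 carries the electron-rich ring A and is a poor acceptor. The closure is an unfavourable equilibrium, and base invites β-elimination or retro-aldol cleavage of A4.
- The single stereocentre of A4 calls for an acetate-type aldol reaction of a methyl ketone, where enantiocontrol is weak, and C4 needs a separate step. The chosen plan uses the donor power of ring A as its driving force instead of working against it.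

**Alternative 3:** hetero-Diels–Alder reaction.
- Cut: O1–C2 and C5–C6 together.
- Forward key step: enantioselective hetero-Diels–Alder reaction of silyloxydiene A6 with aldehyde A7 under a chiral Lewis acid. This gives cis-dihydropyran A8, which is hydrolysed to A5.
- Ground: C2 and C6 are set as a group, but A6 lacks a 1-alkoxy activator and ends in a bulky aryl group. A7 is enolisable, each partner needs several steps of its own, and C4 remains to be set.
- The count of steps is expected to be higher, with no stereocentre gained over the chosen plan.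

Key step: step 7

Assumption: the β-diketones 5, 6, 7 and 8 are written as diketo tautomers although they should be largely enolised; TBS stands for tert-butyldimethylsilyl and Bn for benzyl.

## Steps

**Step 1**
Reactants: 1 3,4-dihydroxy-5-methoxybenzaldehyde
Product: 2 4-(benzyloxy)-3-hydroxy-5-methoxybenzaldehyde
Conditions: BnBr (1.0 equiv), NaHCO3 (1.2 equiv), DMF, 40 °C
Reagents that add atoms: benzyl bromide, BrCc1ccccc1
Why: Williamson ether synthesis under weak base: O4–H is para to the formyl group and is the more acidic phenol, so NaHCO3 ionises it alone and the benzyl group goes to O4 while O3–H stays free.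

**Step 2**
Reactants: 3 4-hydroxy-3-methoxybenzaldehyde (vanillin); 4 pentane-2,4-dione (acetylacetone)
Product: 5 (E)-6-(4-hydroxy-3-methoxyphenyl)hex-5-ene-2,4-dione
Conditions: 4 (3 equiv), B2O3 (0.7 equiv), EtOAc, 80 °C; then 3, B(OnBu)3 (1 equiv), n-BuNH2 (0.2 equiv), 80 °C; 1 M HCl, 60 °C
Reagents that add atoms: none
Why: Pabon condensation (boron-mediated vinylogous aldol condensation): chelation of the β-diketone to boron blocks Knoevenagel reaction at the central CH2 and leaves a terminal CH3 as nucleophile. The excess of 4 holds the reaction at the mono-adduct, and dehydration under conjugation control gives the E-alkene.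

**Step 3**
Reactants: 5 (E)-6-(4-hydroxy-3-methoxyphenyl)hex-5-ene-2,4-dione; 2 4-(benzyloxy)-3-hydroxy-5-methoxybenzaldehyde
Product: 6 (1E,6E)-1-[4-(benzyloxy)-3-hydroxy-5-methoxyphenyl]-7-(4-hydroxy-3-methoxyphenyl)hepta-1,6-diene-3,5-dione
Conditions: 5, B2O3 (0.7 equiv), EtOAc, 80 °C; then 2, B(OnBu)3 (1 equiv), n-BuNH2 (0.2 equiv), 80 °C; 1 M HCl, 60 °C
Reagents that add atoms: none
Why: Second Pabon condensation, at the one remaining CH3 of 5. Free phenols are tolerated in this reaction type, and the new alkene should again be E.

**Step 4**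
Reactants: 6 (1E,6E)-1-[4-(benzyloxy)-3-hydroxy-5-methoxyphenyl]-7-(4-hydroxy-3-methoxyphenyl)hepta-1,6-diene-3,5-dione
Product: 7 (1E,6E)-1-[4-(benzyloxy)-3-(TBSO)-5-methoxyphenyl]-7-[4-(TBSO)-3-methoxyphenyl]hepta-1,6-diene-3,5-dione
Conditions: TBSCl (2.5 equiv), imidazole (5 equiv), DMF, rt
Reagents that add atoms: tert-butyldimethylsilyl chloride, CC(C)(C)[Si](C)(C)Cl
Why: Standard silylation of phenols caps O3' and O4'' in one operation. Any silyl enol ether of the diketone should be lost on aqueous work-up.

**Step 5**
Reactants: 7 (1E,6E)-1-[4-(benzyloxy)-3-(TBSO)-5-methoxyphenyl]-7-[4-(TBSO)-3-methoxyphenyl]hepta-1,6-diene-3,5-dione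
Product: 8 1-[3-(TBSO)-4-hydroxy-5-methoxyphenyl]-7-[4-(TBSO)-3-methoxyphenyl]heptane-3,5-dione
Conditions: H2 (1 atm), 10% Pd/C, EtOAc, rt
Reagents that add atoms: none
Why: Heterogeneous hydrogenation saturates both enone C=C bonds and hydrogenolyses the aryl benzyl ether in the same flask, while aryl silyl ethers and the enolised diketone are left. O4'–H thereby becomes the only free phenol.

**Step 6**
Reactants: 8 1-[3-(TBSO)-4-hydroxy-5-methoxyphenyl]-7-[4-(TBSO)-3-methoxyphenyl]heptane-3,5-dione
Product: 9 (3S,5S)-1-[3-(TBSO)-4-hydroxy-5-methoxyphenyl]-7-[4-(TBSO)-3-methoxyphenyl]heptane-3,5-diol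
Conditions: RuCl2[(S)-BINAP] (1 mol%), H2 (60 atm), EtOH/CH2Cl2, 50 °C
Reagents that add atoms: none
Why: Noyori asymmetric hydrogenation of a β-diketone: chelation of the 1,3-dioxygen unit to ruthenium lets the (S)-BINAP ligand set the first carbinol as S, and the second reduction, again under catalyst control, gives the anti (3S,5S)-diol. As both events favour S, most of the stereochemical error is diverted into the separable syn isomer.

**Step 7**
Reactants: 9 (3S,5S)-1-[3-(TBSO)-4-hydroxy-5-methoxyphenyl]-7-[4-(TBSO)-3-methoxyphenyl]heptane-3,5-diol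
Product: 11 (2S,4R,6S)-2-[3-(TBSO)-4-hydroxy-5-methoxyphenyl]-6-{2-[4-(TBSO)-3-methoxyphenyl]ethyl}oxan-4-ol, via p-quinone methide 10 (not isolated)
Conditions: Ag2O (1.1 equiv), 4 Å MS, CH2Cl2, rt, dark; filter through Celite; PPTS (5 mol%), rt
Reagents that add atoms: none
Why: Ag2O takes two electrons and two protons (O4'–H and one H of chain C1) from the only free phenol, by way of the phenoxyl radical and its disproportionation, and gives p-quinone methide 10; C3' and C5' both carry oxygen, so the radical has no open ortho site for coupling, and ring B, being a silyl ether, is not attacked by this oxidant, which secures C1 over C7. After the silver is filtered off, a trace of acid lets the C5 hydroxyl add to C1 in the 1,6 sense, a 6-exo-trig closure that restores the aromaticity of ring A and forms the O1–C2 bond of the pyran. The C3 hydroxyl can reach C1 only by a 4-exo closure to a strained oxetane that would reopen, so the ring closure itself tells the two carbinols apart and leaves the C3 hydroxyl free for step 8. The new stereocentre C2 is controlled by C6 and C4: in the chair-like transition state the side chain and the hydroxyl are equatorial and the planar quinone methide unit takes the equatorial site, which places H2 axial and gives 2S. As the addition is reversible through 10 under the acid, the kinetic and the thermodynamic preference point to the same all-equatorial isomer. The closest known reaction type is the oxidation of 2,6-disubstituted 4-alkylphenols with Ag2O to p-quinone methides followed by capture by a tethered nucleophile, as in the closure of the ether rings of lignans. Over-oxidation is held back by the near-stoichiometric charge of oxidant and by its removal before the ring is closed.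

**Step 8**
Reactants: 11 (2S,4R,6S)-2-[3-(TBSO)-4-hydroxy-5-methoxyphenyl]-6-{2-[4-(TBSO)-3-methoxyphenyl]ethyl}oxan-4-ol
Product: 12 (2S,4S,6S)-2-[3-(TBSO)-4-hydroxy-5-methoxyphenyl]-6-{2-[4-(TBSO)-3-methoxyphenyl]ethyl}oxan-4-yl acetate
Conditions: PPh3 (2 equiv), DIAD (2 equiv), AcOH (5 equiv), toluene, 0 °C to rt
Reagents that add atoms: acetic acid, CC(=O)O
Why: Mitsunobu reaction: the equatorial alcohol is activated as its oxyphosphonium salt and displaced by acetate in an SN2 step along the axial trajectory, which inverts C4 from R to S and installs the ester in one operation. Acetic acid is far more acidic than the phenol flanked by OMe and OTBS and is used in excess, so it should be the pronucleophile that reacts.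

**Step 9**
Reactants: 12 (2S,4S,6S)-2-[3-(TBSO)-4-hydroxy-5-methoxyphenyl]-6-{2-[4-(TBSO)-3-methoxyphenyl]ethyl}oxan-4-yl acetate
Product: 13 (2S,4S,6S)-2-(3,4-dihydroxy-5-methoxyphenyl)-6-[2-(4-hydroxy-3-methoxyphenyl)ethyl]oxan-4-yl acetate (target)
Conditions: n-Bu4NF (2.2 equiv), AcOH (2.5 equiv), THF, 0 °C, argon
Reagents that add atoms: none
Why: Fluoride cleavage of aryl silyl ethers, buffered with AcOH so that no free phenoxide is present that could attack or shift the acetate. No stereocentre is touched, and exclusion of air protects the catechol.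

## Compound list

1 | 3,4-dihydroxy-5-methoxybenzaldehyde | COc1cc(C=O)cc(O)c1O | starting material
2 | 4-(benzyloxy)-3-hydroxy-5-methoxybenzaldehyde | COc1cc(C=O)cc(O)c1OCc1ccccc1 | intermediate
3 | 4-hydroxy-3-methoxybenzaldehyde (vanillin) | COc1cc(C=O)ccc1O | starting material
4 | pentane-2,4-dione (acetylacetone) | CC(=O)CC(C)=O | starting material
5 | (E)-6-(4-hydroxy-3-methoxyphenyl)hex-5-ene-2,4-dione | COc1cc(/C=C/C(=O)CC(C)=O)ccc1O | intermediate
6 | (1E,6E)-1-[4-(benzyloxy)-3-hydroxy-5-methoxyphenyl]-7-(4-hydroxy-3-methoxyphenyl)hepta-1,6-diene-3,5-dione | COc1cc(/C=C/C(=O)CC(=O)/C=C/c2cc(O)c(OCc3ccccc3)c(OC)c2)ccc1O | intermediate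
7 | (1E,6E)-1-[4-(benzyloxy)-3-(tert-butyldimethylsilyloxy)-5-methoxyphenyl]-7-[4-(tert-butyldimethylsilyloxy)-3-methoxyphenyl]hepta-1,6-diene-3,5-dione | COc1cc(/C=C/C(=O)CC(=O)/C=C/c2cc(O[Si](C)(C)C(C)(C)C)c(OCc3ccccc3)c(OC)c2)ccc1O[Si](C)(C)C(C)(C)C | intermediate
8 | 1-[3-(tert-butyldimethylsilyloxy)-4-hydroxy-5-methoxyphenyl]-7-[4-(tert-butyldimethylsilyloxy)-3-methoxyphenyl]heptane-3,5-dione | COc1cc(CCC(=O)CC(=O)CCc2cc(O[Si](C)(C)C(C)(C)C)c(O)c(OC)c2)ccc1O[Si](C)(C)C(C)(C)C | intermediate
9 | (3S,5S)-1-[3-(tert-butyldimethylsilyloxy)-4-hydroxy-5-methoxyphenyl]-7-[4-(tert-butyldimethylsilyloxy)-3-methoxyphenyl]heptane-3,5-diol | COc1cc(CC[C@H](O)C[C@@H](O)CCc2cc(O[Si](C)(C)C(C)(C)C)c(O)c(OC)c2)ccc1O[Si](C)(C)C(C)(C)C | intermediate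
10 | 2-(tert-butyldimethylsilyloxy)-4-{(3S,5S)-7-[4-(tert-butyldimethylsilyloxy)-3-methoxyphenyl]-3,5-dihydroxyheptylidene}-6-methoxycyclohexa-2,5-dien-1-one (p-quinone methide, exocyclic alkene geometry not defined) | COc1cc(CC[C@H](O)C[C@@H](O)CC=C2C=C(O[Si](C)(C)C(C)(C)C)C(=O)C(OC)=C2)ccc1O[Si](C)(C)C(C)(C)C | intermediate
11 | (2S,4R,6S)-2-[3-(tert-butyldimethylsilyloxy)-4-hydroxy-5-methoxyphenyl]-6-{2-[4-(tert-butyldimethylsilyloxy)-3-methoxyphenyl]ethyl}oxan-4-ol | COc1cc(CC[C@H]2C[C@@H](O)C[C@@H](c3cc(O[Si](C)(C)C(C)(C)C)c(O)c(OC)c3)O2)ccc1O[Si](C)(C)C(C)(C)C | intermediate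
12 | (2S,4S,6S)-2-[3-(tert-butyldimethylsilyloxy)-4-hydroxy-5-methoxyphenyl]-6-{2-[4-(tert-butyldimethylsilyloxy)-3-methoxyphenyl]ethyl}oxan-4-yl acetate | COc1cc(CC[C@H]2C[C@H](OC(C)=O)C[C@@H](c3cc(O[Si](C)(C)C(C)(C)C)c(O)c(OC)c3)O2)ccc1O[Si](C)(C)C(C)(C)C | intermediate
13 | (2S,4S,6S)-2-(3,4-dihydroxy-5-methoxyphenyl)-6-[2-(4-hydroxy-3-methoxyphenyl)ethyl]oxan-4-yl acetate | COc1cc(CC[C@H]2C[C@H](OC(C)=O)C[C@@H](c3cc(O)c(O)c(OC)c3)O2)ccc1O | target

## Step count and least certain steps

Total step count: 9. Longest linear sequence: 8 (steps 1, 3, 4, 5, 6, 7, 8, 9); step 2 runs in parallel.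

**Step 7 (key step).**
- Most likely problems are further oxidation of 11 at its benzylic C–H if closure outruns the filtration, and tautomerisation of 10 by loss of a proton from chain C2. The second process puts an alkene next to the C3 carbinol and exposes that centre to ionisation under the acid.
- Silyl shift from O3' to O4' before oxidation would also take material out of the productive path.
- Fallback, from 9 back to 11: the oxidation is driven on purpose to the ketone level, and the ring is closed by reduction instead of by O-attack on a quinone methide.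
- DDQ (2.2 equiv) in aqueous dioxane should convert the 4-alkylphenol into the C1 aryl ketone F1, which can close reversibly onto its C5 hydroxyl.
- Et3SiH and CF3CO2H in CH2Cl2 at low temperature then reduce the derived cyclic oxocarbenium ion by axial hydride delivery (reductive etherification). This again places ring A equatorial and returns 11.

**Step 8.**
- Elimination of the activated alcohol toward C3 or C5 may compete with substitution, and the free phenol may be drawn in as a competing nucleophile or acyl acceptor.
- Fallback, from 11 back to 12: inversion by oxidation and reduction instead of SN2.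
- Parikh–Doering oxidation (SO3·pyridine, DMSO, Et3N) gives pyranone F4.
- LiBH(s-Bu)3 in THF at −78 °C, with an extra equivalent for the phenol, attacks from the equatorial side and gives the axial alcohol F5.
- Ac2O, pyridine and DMAP give the diacetate F6.
- Pyrrolidine in CH2Cl2 at 0 °C cleaves only the aryl acetate and returns 12.

**Step 6.**
- The second reduction may show eroded anti selectivity, because the hydroxy ketone intermediate binds differently from the diketone. Slow loss of aryl silyl groups in the warm protic medium is also possible.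
- Fallback, from 8 back to 9: only the first stereocentre is set by the catalyst, and the second is relayed from it.
- The hydrogenation with RuCl2[(S)-BINAP] is stopped after uptake of one equivalent of H2. This gives the two regioisomeric (S)-hydroxy ketones, the C5 carbinol F2 and the C3 carbinol F3.
- Hydroxyl-directed Evans–Saksena reduction (Me4NBH(OAc)3, MeCN/AcOH, −30 °C) of the mixture delivers hydride anti in each, and both isomers converge on 9. The lack of regiocontrol in the first reduction therefore has no consequence.

**Step 3.**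
- Amine-catalysed retro-aldol cleavage of the arm already in place may lead to aldehyde exchange between the two ends, and conversion of the hindered aldehyde 2 may be low.
- Fallback, from 5 back to 8: saturation and chain joining change places, so that the exchange pathway is removed by structure.
- H2 over 10% Pd/C in EtOAc turns 5 into the saturated diketone F7.
- The boron-mediated condensation with 2 at its terminal CH3 gives the mono-enone F8.
- TBSCl and imidazole give the bis-silyl ether F9.
- H2 over 10% Pd/C saturates the remaining alkene, removes the benzyl group and returns 8.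

## Further compounds

F1 | step 7 | (3R,5S)-1-[3-(tert-butyldimethylsilyloxy)-4-hydroxy-5-methoxyphenyl]-7-[4-(tert-butyldimethylsilyloxy)-3-methoxyphenyl]-3,5-dihydroxyheptan-1-one | COc1cc(CC[C@H](O)C[C@@H](O)CC(=O)c2cc(O[Si](C)(C)C(C)(C)C)c(O)c(OC)c2)ccc1O[Si](C)(C)C(C)(C)C
F2 | step 6 | (5S)-1-[3-(tert-butyldimethylsilyloxy)-4-hydroxy-5-methoxyphenyl]-7-[4-(tert-butyldimethylsilyloxy)-3-methoxyphenyl]-5-hydroxyheptan-3-one | COc1cc(CC[C@H](O)CC(=O)CCc2cc(O[Si](C)(C)C(C)(C)C)c(O)c(OC)c2)ccc1O[Si](C)(C)C(C)(C)C
F3 | step 6 | (5S)-7-[3-(tert-butyldimethylsilyloxy)-4-hydroxy-5-methoxyphenyl]-1-[4-(tert-butyldimethylsilyloxy)-3-methoxyphenyl]-5-hydroxyheptan-3-one (carbinol at chain C3 of the route) | COc1cc(CCC(=O)C[C@@H](O)CCc2cc(O[Si](C)(C)C(C)(C)C)c(O)c(OC)c2)ccc1O[Si](C)(C)C(C)(C)C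
F4 | step 8 | (2S,6S)-2-[3-(tert-butyldimethylsilyloxy)-4-hydroxy-5-methoxyphenyl]-6-{2-[4-(tert-butyldimethylsilyloxy)-3-methoxyphenyl]ethyl}oxan-4-one | COc1cc(CC[C@H]2CC(=O)C[C@@H](c3cc(O[Si](C)(C)C(C)(C)C)c(O)c(OC)c3)O2)ccc1O[Si](C)(C)C(C)(C)C
F5 | step 8 | (2S,4S,6S)-2-[3-(tert-butyldimethylsilyloxy)-4-hydroxy-5-methoxyphenyl]-6-{2-[4-(tert-butyldimethylsilyloxy)-3-methoxyphenyl]ethyl}oxan-4-ol | COc1cc(CC[C@H]2C[C@H](O)C[C@@H](c3cc(O[Si](C)(C)C(C)(C)C)c(O)c(OC)c3)O2)ccc1O[Si](C)(C)C(C)(C)C
F6 | step 8 | (2S,4S,6S)-2-[4-acetoxy-3-(tert-butyldimethylsilyloxy)-5-methoxyphenyl]-6-{2-[4-(tert-butyldimethylsilyloxy)-3-methoxyphenyl]ethyl}oxan-4-yl acetate | COc1cc(CC[C@H]2C[C@H](OC(C)=O)C[C@@H](c3cc(O[Si](C)(C)C(C)(C)C)c(OC(C)=O)c(OC)c3)O2)ccc1O[Si](C)(C)C(C)(C)C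
F7 | step 3 | 6-(4-hydroxy-3-methoxyphenyl)hexane-2,4-dione | COc1cc(CCC(=O)CC(C)=O)ccc1O
F8 | step 3 | (E)-1-[4-(benzyloxy)-3-hydroxy-5-methoxyphenyl]-7-(4-hydroxy-3-methoxyphenyl)hept-1-ene-3,5-dione | COc1cc(CCC(=O)CC(=O)/C=C/c2cc(O)c(OCc3ccccc3)c(OC)c2)ccc1O
F9 | step 3 | (E)-1-[4-(benzyloxy)-3-(tert-butyldimethylsilyloxy)-5-methoxyphenyl]-7-[4-(tert-butyldimethylsilyloxy)-3-methoxyphenyl]hept-1-ene-3,5-dione | COc1cc(CCC(=O)CC(=O)/C=C/c2cc(O[Si](C)(C)C(C)(C)C)c(OCc3ccccc3)c(OC)c2)ccc1O[Si](C)(C)C(C)(C)C
A1 | alternative 1 | (S)-1-[4-(benzyloxy)-3-methoxyphenyl]hex-5-en-3-ol | COc1cc(CC[C@H](O)CC=C)ccc1OCc1ccccc1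
A2 | alternative 1 | 3,4-bis(benzyloxy)-5-methoxybenzaldehyde | COc1cc(C=O)cc(OCc2ccccc2)c1OCc1ccccc1
A3 | alternative 1 | (2S,4R,6S)-2-[3,4-bis(benzyloxy)-5-methoxyphenyl]-6-{2-[4-(benzyloxy)-3-methoxyphenyl]ethyl}oxan-4-ol | COc1cc(CC[C@H]2C[C@@H](O)C[C@@H](c3cc(OCc4ccccc4)c(OCc4ccccc4)c(OC)c3)O2)ccc1OCc1ccccc1
A4 | alternative 2 | (1E,5S)-1-[3,4-bis(benzyloxy)-5-methoxyphenyl]-7-[4-(benzyloxy)-3-methoxyphenyl]-5-hydroxyhept-1-en-3-one | COc1cc(CC[C@H](O)CC(=O)/C=C/c2cc(OCc3ccccc3)c(OCc3ccccc3)c(OC)c2)ccc1OCc1ccccc1
A5 | alternative 2 | (2S,6S)-2-[3,4-bis(benzyloxy)-5-methoxyphenyl]-6-{2-[4-(benzyloxy)-3-methoxyphenyl]ethyl}oxan-4-one | COc1cc(CC[C@H]2CC(=O)C[C@@H](c3cc(OCc4ccccc4)c(OCc4ccccc4)c(OC)c3)O2)ccc1OCc1ccccc1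
A6 | alternative 3 | {[(3E)-4-[3,4-bis(benzyloxy)-5-methoxyphenyl]buta-1,3-dien-2-yl]oxy}triethylsilane | C=C(O[Si](CC)(CC)CC)/C=C/c1cc(OCc2ccccc2)c(OCc2ccccc2)c(OC)c1
A7 | alternative 3 | 3-[4-(benzyloxy)-3-methoxyphenyl]propanal | COc1cc(CCC=O)ccc1OCc1ccccc1
A8 | alternative 3 | {[(2S,6S)-6-[3,4-bis(benzyloxy)-5-methoxyphenyl]-2-{2-[4-(benzyloxy)-3-methoxyphenyl]ethyl}-3,6-dihydro-2H-pyran-4-yl]oxy}triethylsilane | COc1cc(CC[C@H]2CC(O[Si](CC)(CC)CC)=C[C@@H](c3cc(OCc4ccccc4)c(OCc4ccccc4)c(OC)c3)O2)ccc1OCc1ccccc1
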